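Everything rests on disconnecting the bond between the methine carbon shared by the six- and seven-membered rings and its neighbour in the mono-oxygenated ring C. That methine is benzylic to catechol ring B and para to one of its oxygens, and the ring C carbon is para to the ring C oxygen, so the bond is made as a cation–arene (Friedel–Crafts) closure. A chiral Brønsted acid protonates the stilbene of a simple biaryl keto-stilbene and closes the dihydrophenanthrene ring enantioselectively; in the same flask the ketone condenses onto ring B and closes the seven-membered ring as an alkene. Convex-face hydrogenation then sets the second stereocentre, and demethylation ends the route.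

Key step: step 4

Remark: ring A is the dimethoxy ring of the biaryl that carries the styryl group, ring C the methoxy ring of the biaryl, ring B the dimethoxyphenyl ring of the stilbene, ring D the dimethoxyphenyl ring of the ketone. IDPi is an imidodiphosphorimidate Brønsted acid built from two 3,3'-diaryl-BINOL units with N-triflyl groups. It is assumed that a first run shows which catalyst antipode gives the (S)-methine, and that antipode is used.

Step 1
Reactants: 1 2-bromo-3,5-dimethoxybenzaldehyde; 2 (3-chloro-5-methoxyphenyl)boronic acid
Product: 3 3'-chloro-4,5',6-trimethoxy-[1,1'-biphenyl]-2-carbaldehyde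
Conditions: Pd(dppf)Cl2 (3 mol %), K2CO3, dioxane/H2O, 90 °C
Reagents that add atoms: none
Why: Suzuki–Miyaura coupling in which oxidative addition should take place only at the C–Br bond activated by the ortho-formyl group, the unactivated aryl chloride of 2 staying intact with this catalyst.

Step 2
Reactants: 3 3'-chloro-4,5',6-trimethoxy-[1,1'-biphenyl]-2-carbaldehyde; 4 diethyl (3,4-dimethoxybenzyl)phosphonate
Product: 5 (E)-3'-chloro-2-[2-(3,4-dimethoxyphenyl)ethenyl]-4,5',6-trimethoxy-1,1'-biphenyl
Conditions: KOtBu, THF, 0 °C to rt
Reagents that add atoms: none
Why: Horner–Wadsworth–Emmons olefination of a non-enolisable aryl aldehyde with a benzylic phosphonate, which should give the (E)-stilbene; the alkene geometry is in any case erased in step 4.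

Step 3
Reactants: 5 (E)-3'-chloro-2-[2-(3,4-dimethoxyphenyl)ethenyl]-4,5',6-trimethoxy-1,1'-biphenyl; 6 1-(3,4-dimethoxyphenyl)ethan-1-one
Product: 7 1-(3,4-dimethoxyphenyl)-2-{2'-[(E)-2-(3,4-dimethoxyphenyl)ethenyl]-4',5,6'-trimethoxy-[1,1'-biphenyl]-3-yl}ethan-1-one
Conditions: Pd2(dba)3 (2 mol %), XPhos (8 mol %), NaOtBu, toluene, 80 °C
Reagents that add atoms: none
Why: Palladium-catalysed α-arylation of a methyl ketone enolate with an aryl chloride (Buchwald–Hartwig type), in which the bulky biaryl phosphine should allow oxidative addition of the chloride and favour monoarylation while the internal stilbene stays inert.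

Step 4
Reactants: 7 1-(3,4-dimethoxyphenyl)-2-{2'-[(E)-2-(3,4-dimethoxyphenyl)ethenyl]-4',5,6'-trimethoxy-[1,1'-biphenyl]-3-yl}ethan-1-one
Product: 9 (S)-pentacyclic triaryl alkene heptamethyl ether, via (S)-dihydrophenanthrene ketone 8 (not isolated)
Conditions: chiral IDPi acid (10 mol %), CHCl3 (0.01 M), 4 Å MS, 40 °C; then MsOH (10 equiv), 0 to 40 °C, same flask; Et3N quench
Reagents that add atoms: none
Why: Proposed new method: the strong confined acid should protonate the stilbene at the carbon next to ring A, since only the other carbon gives a cation stabilised by the para-methoxy group of ring B, and this benzylic cation, held as a contact ion pair by the chiral imidodiphosphorimidate anion, is captured by the ring C carbon that lies para to the methoxy group and ortho to the biaryl bond. The closest known reaction types are the asymmetric intramolecular hydroarylation of olefins catalysed by strong confined chiral Brønsted acids and the achiral acid-mediated cycloisomerisation of 2-styrylbiaryls to 9-aryl-9,10-dihydrophenanthrenes; the enantioselective version on a stilbene with an anisole-type ring is not established. This first closure is a 6-endo-trig Friedel–Crafts alkylation that forms the dihydrophenanthrene ring and the methine stereocentre, whose (S) configuration is set by the chiral anion (catalyst control), both alkene isomers converging on the same cation. In the second stage MsOH activates the ketone, the now adjacent ring B attacks the carbonyl carbon through its carbon para to a methoxy group (7-exo-trig Friedel–Crafts hydroxyalkylation) and loss of water gives the conjugated alkene, a cyclodehydration of the Bradsher type that creates no stereocentre. The step needs the cation at the right alkene carbon (secured by the para-methoxy group of ring B against the meta-methoxy groups of ring A), attack para and not ortho to the ring C oxygen (secured by the para preference of stabilised benzylic cations, and only this mode brings the ketone within reach of ring B), and intramolecular capture over dimerisation (secured by dilution).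

Step 5
Reactants: 9 (S)-pentacyclic triaryl alkene heptamethyl ether
Product: 10 (S,R)-heptamethyl ether of the target
Conditions: H2 (3 bar), Pd/C (10 wt %), EtOAc/EtOH, rt
Reagents that add atoms: none
Why: Heterogeneous syn-hydrogenation of a triaryl-substituted alkene: the seven-membered ring is a boat whose concave face is screened by the sloping rings B and C, and because the dihydrophenanthrene fusion holds the existing methine hydrogen in the flagpole position of the convex face, hydrogen should add from that open face, placing the new C–H cis to it and the dimethoxyphenyl group pseudo-equatorial, which is the (R) centre of the target.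

Step 6
Reactants: 10 (S,R)-heptamethyl ether of the target
Product: 11 CNP0306974.2
Conditions: BBr3 (14 equiv), CH2Cl2, −78 °C to rt; then H2O, 0 °C, under argon
Reagents that add atoms: none
Why: Lewis-acid cleavage of all seven aryl methyl ethers (BBr3 demethylation), which should leave the carbon framework and both benzylic stereocentres untouched because neither carries a leaving group.

Compound list
1 | 2-bromo-3,5-dimethoxybenzaldehyde | COc1cc(OC)c(Br)c(C=O)c1 | starting material
2 | (3-chloro-5-methoxyphenyl)boronic acid | COc1cc(Cl)cc(B(O)O)c1 | starting material
3 | 3'-chloro-4,5',6-trimethoxy-[1,1'-biphenyl]-2-carbaldehyde | COc1cc(OC)c(-c2cc(OC)cc(Cl)c2)c(C=O)c1 | intermediate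
4 | diethyl (3,4-dimethoxybenzyl)phosphonate | CCOP(=O)(OCC)Cc1ccc(OC)c(OC)c1 | starting material
5 | (E)-3'-chloro-2-[2-(3,4-dimethoxyphenyl)ethenyl]-4,5',6-trimethoxy-1,1'-biphenyl | COc1cc(OC)c(-c2cc(OC)cc(Cl)c2)c(/C=C/c2ccc(OC)c(OC)c2)c1 | intermediate
6 | 1-(3,4-dimethoxyphenyl)ethan-1-one (3',4'-dimethoxyacetophenone) | CC(=O)c1ccc(OC)c(OC)c1 | starting material
7 | 1-(3,4-dimethoxyphenyl)-2-{2'-[(E)-2-(3,4-dimethoxyphenyl)ethenyl]-4',5,6'-trimethoxy-[1,1'-biphenyl]-3-yl}ethan-1-one | COc1cc(OC)c(-c2cc(OC)cc(CC(=O)c3ccc(OC)c(OC)c3)c2)c(/C=C/c2ccc(OC)c(OC)c2)c1 | intermediate
8 | (S)-dihydrophenanthrene ketone: 2-[(9S)-9-(3,4-dimethoxyphenyl)-2,4,6-trimethoxy-9,10-dihydrophenanthren-8-yl]-1-(3,4-dimethoxyphenyl)ethan-1-one | COc1cc(OC)c2c(c1)C[C@@H](c1ccc(OC)c(OC)c1)c1c-2cc(OC)cc1CC(=O)c1ccc(OC)c(OC)c1 | intermediate (not isolated)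
9 | (S)-pentacyclic triaryl alkene heptamethyl ether: compound 8 in which the former ketone carbon is bonded to C-6 of the 9-aryl ring (ring B) and double-bonded to the former CH2 carbon, closing the seven-membered ring; methine (S) | COc1cc(OC)c2c(c1)C[C@H]1c3cc(OC)c(OC)cc3C(c3ccc(OC)c(OC)c3)=Cc3cc(OC)cc-2c31 | intermediate
10 | (S,R)-heptamethyl ether of the target: compound 9 with the C=C bond saturated; dihydrophenanthrene methine (S), aryl-bearing CH of the seven-membered ring (R), the two methine hydrogens cis | COc1cc(OC)c2c(c1)C[C@H]1c3cc(OC)c(OC)cc3[C@@H](c3ccc(OC)c(OC)c3)Cc3cc(OC)cc-2c31 | intermediate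
11 | CNP0306974.2: the heptaphenol of 10, that is (9S)-9,10-dihydrophenanthrene-2,4,6-triol whose C-9 carries a 4,5-dihydroxy-1,2-phenylene ring joined through its second ortho carbon by an (R)-CH(3,4-dihydroxyphenyl)–CH2 bridge to C-8 | Oc1cc(O)c2c(c1)C[C@H]1c3cc(O)c(O)cc3[C@@H](c3ccc(O)c(O)c3)Cc3cc(O)cc-2c31 | target

Total step count: 6. Longest linear sequence: 6 steps (1 to 3 to 5 to 7 to 9 to 10 to 11).

Steps most likely to fail

Step 4 (bears the label). What may go wrong is poor discrimination of the two faces of the benzylic cation inside the ion pair, or closure ortho instead of para to the ring C methoxy group. The fallback uses known chemistry and sets out from 7. Treatment with MsOH alone in CH2Cl2 (0 to 40 °C) is an ordinary acid-mediated hydroarylation followed by cyclodehydration. It should give the racemic dihydrophenanthrene ketone F1 in the flask and from it the racemic pentacyclic alkene F2. F2 is resolved by preparative HPLC on an amylose tris(3,5-dimethylphenylcarbamate) phase. The (S)-enantiomer is compound 9, where the route is rejoined, and the (R)-enantiomer of the alkene F3 is set aside.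

Step 5. What may go wrong is slow hydrogen uptake at the hindered triaryl-substituted double bond, or delivery of hydrogen to the concave face. The fallback sets out from 9 and changes the stereo-determining event to an ionic hydrogenation with Et3SiH and TFA in CH2Cl2 at 0 °C. Protonation at the CH carbon of the alkene gives the doubly benzylic cation, and the bulky silane should transfer hydride to its open convex face. The route is rejoined at 10, and no compound outside the list is made (F0).

Step 6. What may go wrong is incomplete cleavage of the seven ethers, acid-induced ionisation of the electron-rich benzylic C–C bonds, or oxidation of the catechols during work-up. The fallback sets out from 10 and replaces the Lewis acid by a nucleophilic demethylation under basic conditions: NaSEt in DMF at 140 °C under argon, then aqueous HCl. The route is rejoined at 11, and no compound outside the list is made (F0).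

Further compounds
F1 | step 4 | racemic dihydrophenanthrene ketone (racemate of 8) | COc1cc(OC)c2c(c1)CC(c1ccc(OC)c(OC)c1)c1c-2cc(OC)cc1CC(=O)c1ccc(OC)c(OC)c1
F2 | step 4 | racemic pentacyclic alkene (racemate of 9) | COc1cc(OC)c2c(c1)CC1c3cc(OC)c(OC)cc3C(c3ccc(OC)c(OC)c3)=Cc3cc(OC)cc-2c31
F3 | step 4 | (R)-enantiomer of the alkene 9 | COc1cc(OC)c2c(c1)C[C@@H]1c3cc(OC)c(OC)cc3C(c3ccc(OC)c(OC)c3)=Cc3cc(OC)cc-2c31
F0 | step 5 | none | none
F0 | step 6 | none | none
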